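Readings and results come from a simulation for an exercise, noise included.

It is tempting to run the target readings of the south-west flask straight on from 20.0 h to 4.0 d, but what that flask can still give depends on how much of its substrate remains to react.

common to all: gas phase 1.6 mM (held)
- south-west: substrate 17 mM; the very flask that is asked about, followed so far
- south-east: substrate 8.5 mM; run made earlier
- flask: substrate 17 mM; time 4.0 d

| run | time / h | target / % | substrate / % |
|---|---|---|---|
| south-west | 1.33 | 0.1 | 96.5 |
| south-west | 4.00 | 3.4 | 91.6 |
| south-west | 6.00 | 4.0 | 84.9 |
| south-west | 10.0 | 6.3 | 76.3 |
| south-west | 15.0 | 9.5 | 66.8 |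
| south-west | 20.0 | 11.2 | 59.7 |
| south-east | 6.00 | 6.6 | 86.7 |
| south-east | 12.0 | 13.5 | 74.7 |
| south-east | 20.0 | 21.1 | 59.5 |
| south-east | 25.0 | 25.9 | 51.0 |
| south-east | 30.0 | 29.1 | 43.4 |
| south-east | 40.0 | 35.3 | 29.3 |

(each reading ± 0.5 percentage points)

- at the start none of the gas phase is in solution

- the target standing at 4.0 d, as a percentage of the substrate charged
- the change that raises the amount of target at 4.0 d, in percent of the substrate charged most ("none" if none brings more than 2 percentage points) (spring / dusk / none)
- amount of target at 4.0 d, in percent of the substrate charged, after dusk

- spring: doubling the saturation concentration of gas phase, all else as stated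
- dusk: doubling the transfer coefficient of the gas phase, all else as stated

Two numbers carry the south-west flask to 4.0 d: how much substrate has gone, and what share of the lost substrate stands as target, the selectivity. One half-life fewer in our reckoning lowers the answer by 2.3 percentage points, while the south-east share in place of the south-west share raises it by 20 points, so the share weighs more than the count.

Now the numbers. The south-west substrate falls to 59.7 % by 20.0 h, a half-life of 26.9 h. The half-life count, the time asked divided by that half-life, is 3.57, which leaves 8.41 % of the substrate. The south-east run, with its smaller charge, reads a shorter half-life late on, 19.6 h, so we take that remainder as probably too high. The south-west share so far is 27.8 %, the south-east share 49.9 %. We commit to the flask's own share, which gives 25.5 % of target.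

The forecast gives 40 %, spring as the best change, and 60 % after dusk, on the ground that the target “forms at the same absolute rate in both runs”.

The flask gives 25.9 %, and 26.4 % after dusk; the answer to the best change is none, with spring adding 0.047 points and dusk 0.55 points, both below 2 points.

    gas phase ⇌ dissolved gas, rate k1*(csat - [dissolved gas]) (kL = 2.35 × 10⁻⁵ /s)
    substrate + dissolved gas → target (k = 0.0218 /M/s)
    substrate → side product (k = 8.02 × 10⁻⁷ /s)
    target → over-reaction product (k = 4.15 × 10⁻⁶ /s)
    2 substrate → self-condensation product (k = 1.44 × 10⁻⁴ /M/s)

For the same flask read at 40 h, a half-life count of 1.49 gives 35.6 % of substrate and the flask holds 35.6 %; at 4.00 d it holds 2.93 %, less than the 8.41 % from our count of 3.57. At that time target is made at 0.551 of the rate at which it is used up, and at 8.00 d the flask holds 6.97 % of target.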